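In a closed flask each portion of substrate gets the same time, in a stirred tank a spread of times, and in a dosed flask the last portion arrives at the end, so I counted the lifetimes each set-up grants.

| flask | substrate | precatalyst | remark | time |
|---|---|---|---|---|
| maple | 0.050 M | 7.5 mM | run made earlier |  |
| oak | 0.050 M | 3.8 mM | run made earlier |  |
| ash | 0.050 M | 15 mM | run made earlier |  |
| alder | 0.10 M | 7.5 mM | run made earlier |  |
| delta | 0.050 M | 7.5 mM | everything together in a closed stirred flask, run for 10 h | 10 h |
| gamma | 0.050 M | 7.5 mM | a single well-mixed tank run continuously and read at steady state, 100 h in it on average |  |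
| epsilon | 0.050 M | 7.5 mM | one stirred flow tank at steady state, fed with the mixture as stated, mean residence time 10 h |  |
| zeta | 0.050 M (fed, over 10.0 h) | 7.5 mM | a stirred flask in which substrate is dosed at a steady rate over 10.0 h without added volume, worked up at 10 h | 10 h |

| run | time / h | target / % | isomer of the product / % |
|---|---|---|---|
| maple | 0.833 | 0 | 5.4 |
| maple | 1.33 | 3.1 | 10.8 |
| maple | 2.00 | 5.4 | 18.7 |
| maple | 4.00 | 17.0 | 28.0 |
| maple | 6.00 | 28.1 | 32.2 |
| maple | 10.0 | 41.1 | 35.6 |
| oak | 1.00 | 0 | 5.1 |
| oak | 1.50 | 1.8 | 6.6 |
| oak | 2.50 | 2.9 | 13.5 |
| oak | 4.00 | 8.6 | 19.8 |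
| oak | 8.00 | 20.1 | 29.1 |
| oak | 12.0 | 29.8 | 33.3 |
| ash | 2.00 | 12.3 | 25.6 |
| ash | 4.00 | 31.1 | 33.6 |
| ash | 6.00 | 43.5 | 35.5 |
| ash | 8.00 | 49.1 | 34.7 |
| ash | 10.0 | 53.3 | 32.9 |
| ash | 12.0 | 52.9 | 33.7 |
| alder | 2.50 | 7.7 | 20.9 |
| alder | 5.00 | 21.0 | 31.1 |
| alder | 8.00 | 32.8 | 32.3 |
| alder | 10.0 | 41.0 | 33.8 |
| alder | 12.0 | 45.2 | 34.4 |

(scatter of a reading: 1 percentage point)

- the set-up with the highest share of target in all that became target or isomer of the product, at the outlet or at the end ("none" if the first two lie within 2 percentage points) (delta / gamma / epsilon / zeta / none)
- share of target in all that became target or isomer of the product, at the outlet or at the end, delta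
- share of target in all that became target or isomer of the product, at the outlet or at the end, gamma
- share of target in all that became target or isomer of the product, at the outlet or at the end, epsilon
- share of target in all that became target or isomer of the product, at the outlet or at the end, zeta

- the stated concentrations are those of everything mixed, before any reaction; amounts are the same in each set-up
- the feed brings no volume worth counting
- the earlier runs were made in a closed, stirred flask

Two extreme flasks can be solved in the head. Stopped early, maple stood under kinetic control: it read 0 % target beside 5.4 % isomer at 0.833 h, a share near zero. Left long, ash came under thermodynamic control: it levelled at target 53.1 % and isomer 33.3 %, a read share of 61.5 %. Between them, I placed each flask by a count of lifetimes.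

Ash's target gap to that level shrank from 41 percentage points at 2.00 h to 9.6 points at 6.00 h, which gave ash a read lifetime of 2.76 h. Precatalyst and time traded against each other: oak, with half maple's precatalyst, read isomer 29.1 % at 8.00 h, and maple 28.0 % at 4.00 h. Alder, with twice the substrate, read target 41.0 % at 10.0 h, where maple read 41.1 %. So I put the lifetime at 7.5 mM of precatalyst at 5.53 h: the time in which the gap to equilibrium shrinks by a factor of e.

Counted as one first-order approach, a closed flask keeps the exponential of minus the count as its gap, a tank one part in one plus the count, and an evenly dosed flask the closed flask's gap averaged over its ages. Delta had 1.81 lifetimes and kept 16.4 %. Epsilon, with the same count, kept 35.6 %, and zeta 46.2 %. Gamma had 18.1 lifetimes and kept less than the others, 5.24 %. My count gave an order of the shares, smallest gap first, and no percentages.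

The forecast named gamma best, with 59.4 % for gamma, 53.8 % for delta, 50 % for epsilon and 44 % for zeta, reading the level in ash as equilibrium with “no sign of catalyst death”.

The flasks gave gamma 60.0 %, delta 54.7 %, epsilon 51.3 % and zeta 46.1 %, so gamma led delta by 5.3 points against a margin of 2 points.

    precatalyst → catalyst (k = 0.0177 min⁻¹)
    isomer of the product + catalyst ⇌ substrate + catalyst, rate k2*[catalyst]*[isomer of the product] forward; the back reaction follows from the equilibrium constant (k = 0.159 M⁻¹ min⁻¹)
    target + catalyst ⇌ isomer of the product + catalyst, rate k3*[catalyst]*[target] forward; the back reaction follows from the equilibrium constant (K = 0.635, k = 0.365 M⁻¹ min⁻¹)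
    substrate + catalyst ⇌ target + catalyst, rate k4*[substrate]*[catalyst] forward; the back reaction follows from the equilibrium constant (K = 4.15, k = 0.0557 M⁻¹ min⁻¹)

Zeta ended with 47.0 % of its charge still substrate, against 24.1 % in delta. For the neighbour of zeta with 0.019 M of precatalyst I reckoned a lifetime of 2.18 h, hence 4.58 lifetimes and a gap of 21.6 %. That neighbour's share reached 55.8 %, with 28 % of the charged substrate still there.

The data were computed with constants of no real substance; scatter was added.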